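**Retrosynthetic overview**

1. Rings: A = dioxygenated ring whose ether oxygen goes to B; B = meta-linked ring; C = para-linked ring; D = dioxygenated ring whose ether oxygen goes to C. The target comes from a 20-membered ketone (C=O on the bridge carbon next to ring C, both phenols as mesylates) by Wolff–Kishner reduction with loss of the sulfonates.
2. Key disconnection: the bond between that carbonyl carbon and the ring C carbon para to the D–O–C ether oxygen. This opens the macrocycle to a linear arylacetic acid (B–O–A–CH2CH2–D–O–C) in which ring C is a plain phenoxy group; forward, a Friedel–Crafts macrocyclisation at a C–H bond.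
3. Enabling feature: ring C is 1,4-disubstituted, so the carbon to be bonded lies para to the ether oxygen and between two CH positions. It is the one activated, unhindered C–H once rings A and D are switched off as mesylates; ring B cannot reach its own side chain.
4. The seco acid comes from a Wittig/hydrogenation construction of the A–CH2CH2–D bridge, joining a ring C–O–D phosphonium salt (Chan–Lam ether) to a ring B–O–A aldehyde (SNAr ether).
5. Ring order: the four benzene rings are bought; the only ring made is the 20-membered macrocycle, in the penultimate step.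

Key step: step 9

Remark: the target has no stereocentre to set; the two benzyloxy aldehydes used as starting materials are treated as catalogue compounds.

**Route**

Step 1
Reactants: 1 4-(benzyloxy)-3-hydroxybenzaldehyde; 2 phenylboronic acid
Product: 3 4-(benzyloxy)-3-phenoxybenzaldehyde
Conditions: Cu(OAc)2 (20 mol%), pyridine, 4 Å MS, CH2Cl2, O2 (1 atm), rt
Reagents that add atoms: none
Why: Chan–Lam oxidative C–O coupling, in which the copper phenoxide of 1 is transmetallated by the boronic acid and reductive elimination from trivalent copper should give the diaryl ether at room temperature without touching aldehyde or benzyl ether.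

Step 2
Reactants: 3 4-(benzyloxy)-3-phenoxybenzaldehyde
Product: 4 [4-(benzyloxy)-3-phenoxyphenyl]methanol
Conditions: NaBH4, MeOH–THF, 0 °C
Reagents that add atoms: none
Why: Hydride 1,2-reduction of the aldehyde by NaBH4; the ethers are inert.

Step 3
Reactants: 4 [4-(benzyloxy)-3-phenoxyphenyl]methanol
Product: 5 {[4-(benzyloxy)-3-phenoxyphenyl]methyl}triphenylphosphonium bromide
Conditions: Ph3P·HBr, MeCN, reflux
Reagents that add atoms: triphenylphosphine hydrobromide, [Br-].c1ccc(cc1)[PH+](c1ccccc1)c1ccccc1
Why: The electron-rich benzylic alcohol should be converted in situ into the benzylic bromide and displaced by PPh3 (phosphonium salt formation), giving the Wittig salt in one operation.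

Step 4
Reactants: 6 3-(benzyloxy)-4-fluorobenzaldehyde; 7 methyl 2-(3-hydroxyphenyl)acetate
Product: 8 methyl 2-{3-[2-(benzyloxy)-4-formylphenoxy]phenyl}acetate
Conditions: K2CO3, DMF, 110 °C
Reagents that add atoms: none
Why: Nucleophilic aromatic substitution (SNAr), in which the para-formyl group stabilises the Meisenheimer adduct so that the phenoxide of 7 displaces fluoride, while carbonate is too weak to enolise the arylacetate.

Step 5
Reactants: 5 {[4-(benzyloxy)-3-phenoxyphenyl]methyl}triphenylphosphonium bromide; 8 methyl 2-{3-[2-(benzyloxy)-4-formylphenoxy]phenyl}acetate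
Product: 10 methyl 2-{3-[2-(benzyloxy)-4-{2-[4-(benzyloxy)-3-phenoxyphenyl]ethenyl}phenoxy]phenyl}acetate (E/Z mixture), via ylide 9 (not isolated)
Conditions: NaN(SiMe3)2, THF, 0 °C; then 8, −78 °C to rt
Reagents that add atoms: none
Why: Wittig olefination by the semi-stabilised benzylic ylide, formed before 8 is added so that no free base meets the arylacetate; the alkene geometry is irrelevant because the double bond is hydrogenated next.

Step 6
Reactants: 10 methyl 2-{3-[2-(benzyloxy)-4-{2-[4-(benzyloxy)-3-phenoxyphenyl]ethenyl}phenoxy]phenyl}acetate (E/Z mixture)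
Product: 11 methyl 2-{3-[2-hydroxy-4-{2-(4-hydroxy-3-phenoxyphenyl)ethyl}phenoxy]phenyl}acetate
Conditions: H2 (1 atm), 10% Pd/C, EtOAc–MeOH, rt
Reagents that add atoms: none
Why: Heterogeneous catalytic hydrogenation should saturate the stilbene and hydrogenolyse both benzyl ethers in the same operation, diaryl ethers and the methyl ester being inert.

Step 7
Reactants: 11 methyl 2-{3-[2-hydroxy-4-{2-(4-hydroxy-3-phenoxyphenyl)ethyl}phenoxy]phenyl}acetate
Product: 12 methyl 2-{3-[2-(methanesulfonyloxy)-4-{2-[4-(methanesulfonyloxy)-3-phenoxyphenyl]ethyl}phenoxy]phenyl}acetate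
Conditions: MsCl, NEt3, CH2Cl2, 0 °C
Reagents that add atoms: methanesulfonyl chloride, CS(=O)(=O)Cl
Why: O-Sulfonylation of both phenols, which protects them and, through the electron-withdrawing sulfonate groups, deactivates rings A and D for the electrophilic step to come.

Step 8
Reactants: 12 methyl 2-{3-[2-(methanesulfonyloxy)-4-{2-[4-(methanesulfonyloxy)-3-phenoxyphenyl]ethyl}phenoxy]phenyl}acetate
Product: 13 2-{3-[2-(methanesulfonyloxy)-4-{2-[4-(methanesulfonyloxy)-3-phenoxyphenyl]ethyl}phenoxy]phenyl}acetic acid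
Conditions: 4 M aq HCl, 1,4-dioxane, 85 °C
Reagents that add atoms: water, O
Why: Acid-catalysed ester hydrolysis (AAC2) is chosen because aryl sulfonates and diaryl ethers are stable to aqueous acid, whereas hydroxide would begin to cleave the mesylates.

Step 9
Reactants: 13 2-{3-[2-(methanesulfonyloxy)-4-{2-[4-(methanesulfonyloxy)-3-phenoxyphenyl]ethyl}phenoxy]phenyl}acetic acid
Product: 15 macrocyclic ketone bis(methanesulfonate) (the 20-membered ring of the target with C=O on the bridge carbon bonded to ring C and OSO2Me in place of both OH), via acid chloride 14 (not isolated)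
Conditions: (COCl)2, cat. DMF, CH2Cl2, rt; then syringe-pump addition (16 h) to AlCl3 (4 equiv), CH2Cl2–MeNO2, 0 °C to rt, final 1 mM
Reagents that add atoms: oxalyl chloride, O=C(Cl)C(Cl)=O (supplies the chlorine of 14; no atom of it remains in 15)
Why: Oxalyl chloride converts 13 into acid chloride 14, which AlCl3 ionises to an arylacetyl acylium ion that attacks the para C–H of the phenoxy ring C (Wheland intermediate, loss of a proton), an intramolecular Friedel–Crafts acylation that forms the bond between the future bridge carbon and ring C. The closest known reaction type is the pseudo-high-dilution Friedel–Crafts macrocyclisation of ω-arylalkanoyl chlorides to para-bridged ketones and of aryl ether acid chlorides to macrocyclic aryl ether ketones. The one ring formed, the 20-membered ring, is closed by macrocyclising electrophilic aromatic substitution (end-to-end attack of the chain terminus on an arene carbon), and no stereocentre is created. The step needs intramolecular to beat intermolecular acylation, which slow addition into dilute AlCl3 should secure, and it needs one carbon to be chosen among four rings. That carbon is the only one para to an ether oxygen with two unsubstituted neighbours; rings A and D are deactivated by their sulfonates and could close only strained 8-, 9- or 14-membered cyclophane rings, and ring B cannot reach its own chain and is deactivated by the acylium side chain. The ketone formed is the temporary handle that step 10 removes.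

Step 10
Reactants: 15 macrocyclic ketone bis(methanesulfonate)
Product: 17 target CNP0329842.0, via hydrazone 16 (not isolated)
Conditions: N2H4·H2O, diethylene glycol, 120 °C; then KOH, 195 °C; aq HCl work-up
Reagents that add atoms: hydrazine (as hydrate), NN (supplies the nitrogen of 16; no atom of it remains in 17)
Why: Wolff–Kishner reduction (Huang-Minlon procedure) in which the hydrazone is formed before base is added, so that KOH at 195 °C drives loss of N2 to the CH2CH2 bridge and cleaves both aryl mesylates while ring C is no longer an acyl-activated ring next to the ring D phenoxide (no O-to-O aryl migration).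

**Compound list**

1 | 4-(benzyloxy)-3-hydroxybenzaldehyde | O=Cc1ccc(OCc2ccccc2)c(O)c1 | starting material
2 | phenylboronic acid | OB(O)c1ccccc1 | starting material
3 | 4-(benzyloxy)-3-phenoxybenzaldehyde | O=Cc1ccc(OCc2ccccc2)c(Oc2ccccc2)c1 | intermediate
4 | [4-(benzyloxy)-3-phenoxyphenyl]methanol | OCc1ccc(OCc2ccccc2)c(Oc2ccccc2)c1 | intermediate
5 | {[4-(benzyloxy)-3-phenoxyphenyl]methyl}triphenylphosphonium bromide | [Br-].c1ccc(cc1)[P+](Cc1ccc(OCc2ccccc2)c(Oc2ccccc2)c1)(c1ccccc1)c1ccccc1 | intermediate
6 | 3-(benzyloxy)-4-fluorobenzaldehyde | O=Cc1ccc(F)c(OCc2ccccc2)c1 | starting material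
7 | methyl 2-(3-hydroxyphenyl)acetate | COC(=O)Cc1cccc(O)c1 | starting material
8 | methyl 2-{3-[2-(benzyloxy)-4-formylphenoxy]phenyl}acetate | COC(=O)Cc1cccc(Oc2ccc(C=O)cc2OCc2ccccc2)c1 | intermediate
9 | {[4-(benzyloxy)-3-phenoxyphenyl]methylidene}triphenylphosphorane (ylide, not isolated) | C(=P(c1ccccc1)(c1ccccc1)c1ccccc1)c1ccc(OCc2ccccc2)c(Oc2ccccc2)c1 | intermediate
10 | methyl 2-{3-[2-(benzyloxy)-4-{2-[4-(benzyloxy)-3-phenoxyphenyl]ethenyl}phenoxy]phenyl}acetate (E/Z mixture) | COC(=O)Cc1cccc(Oc2ccc(C=Cc3ccc(OCc4ccccc4)c(Oc4ccccc4)c3)cc2OCc2ccccc2)c1 | intermediate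
11 | methyl 2-{3-[2-hydroxy-4-{2-(4-hydroxy-3-phenoxyphenyl)ethyl}phenoxy]phenyl}acetate | COC(=O)Cc1cccc(Oc2ccc(CCc3ccc(O)c(Oc4ccccc4)c3)cc2O)c1 | intermediate
12 | methyl 2-{3-[2-(methanesulfonyloxy)-4-{2-[4-(methanesulfonyloxy)-3-phenoxyphenyl]ethyl}phenoxy]phenyl}acetate | COC(=O)Cc1cccc(Oc2ccc(CCc3ccc(OS(C)(=O)=O)c(Oc4ccccc4)c3)cc2OS(C)(=O)=O)c1 | intermediate
13 | 2-{3-[2-(methanesulfonyloxy)-4-{2-[4-(methanesulfonyloxy)-3-phenoxyphenyl]ethyl}phenoxy]phenyl}acetic acid | OC(=O)Cc1cccc(Oc2ccc(CCc3ccc(OS(C)(=O)=O)c(Oc4ccccc4)c3)cc2OS(C)(=O)=O)c1 | intermediate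
14 | 2-{3-[2-(methanesulfonyloxy)-4-{2-[4-(methanesulfonyloxy)-3-phenoxyphenyl]ethyl}phenoxy]phenyl}acetyl chloride (not isolated) | ClC(=O)Cc1cccc(Oc2ccc(CCc3ccc(OS(C)(=O)=O)c(Oc4ccccc4)c3)cc2OS(C)(=O)=O)c1 | intermediate
15 | macrocyclic ketone bis(methanesulfonate): 20-membered ring of the target with C=O on the bridge carbon bonded to ring C and OSO2Me in place of both OH | CS(=O)(=O)Oc1cc2ccc1Oc1cccc(c1)CC(=O)c1ccc(cc1)Oc1cc(ccc1OS(C)(=O)=O)CC2 | intermediate
16 | hydrazone of 15 (not isolated) | CS(=O)(=O)Oc1cc2ccc1Oc1cccc(c1)CC(=NN)c1ccc(cc1)Oc1cc(ccc1OS(C)(=O)=O)CC2 | intermediate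
17 | CNP0329842.0 | Oc1cc2ccc1Oc1cccc(c1)CCc1ccc(cc1)Oc1cc(ccc1O)CC2 | target

**Step count and risks**

Total steps: 10. Longest linear sequence: 9 steps (steps 1, 2, 3, 5, 6, 7, 8, 9, 10).

Steps most likely to fail:

Step 9. What may go wrong: intermolecular acylation (chain growth) overtaking the 20-membered closure, or attack of the acylium ion at the para-to-oxygen positions of rings B and D. The fallback closes the same bond by ipso substitution of a silyl group (known acyldesilylation chemistry); it sets out from 1 and 8 and returns at 15.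
- Compound 1 is coupled with [4-(trimethylsilyl)phenyl]boronic acid as in step 1 to give 4-(benzyloxy)-3-[4-(trimethylsilyl)phenoxy]benzaldehyde F1.
- So that the acid-labile aryl–silicon bond never meets Ph3P·HBr, the Wittig roles are exchanged. NaBH4 reduces 8 to methyl 2-{3-[2-(benzyloxy)-4-(hydroxymethyl)phenoxy]phenyl}acetate F2, and Ph3P·HBr converts this into ({3-(benzyloxy)-4-[3-(2-methoxy-2-oxoethyl)phenoxy]phenyl}methyl)triphenylphosphonium bromide F3.
- NaN(SiMe3)2 gives the ylide methyl 2-(3-{2-(benzyloxy)-4-[(triphenylphosphoranylidene)methyl]phenoxy}phenyl)acetate F4, which with F1 gives the stilbene methyl 2-{3-[2-(benzyloxy)-4-(2-{4-(benzyloxy)-3-[4-(trimethylsilyl)phenoxy]phenyl}ethenyl)phenoxy]phenyl}acetate F5.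
- H2 over Pd/C gives the bis-phenol methyl 2-{3-[2-hydroxy-4-(2-{4-hydroxy-3-[4-(trimethylsilyl)phenoxy]phenyl}ethyl)phenoxy]phenyl}acetate F6, and MsCl/NEt3 gives methyl 2-{3-[2-(methanesulfonyloxy)-4-(2-{4-(methanesulfonyloxy)-3-[4-(trimethylsilyl)phenoxy]phenyl}ethyl)phenoxy]phenyl}acetate F7.
- Me3SnOH in 1,2-dichloroethane at 80 °C (neutral ester cleavage, since aqueous acid would remove silicon) gives 2-{3-[2-(methanesulfonyloxy)-4-(2-{4-(methanesulfonyloxy)-3-[4-(trimethylsilyl)phenoxy]phenyl}ethyl)phenoxy]phenyl}acetic acid F8.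
- 1-Chloro-N,N,2-trimethylprop-1-en-1-amine converts F8, without free HCl, into 2-{3-[2-(methanesulfonyloxy)-4-(2-{4-(methanesulfonyloxy)-3-[4-(trimethylsilyl)phenoxy]phenyl}ethyl)phenoxy]phenyl}acetyl chloride F9.
- Slow addition of F9 to AlCl3 as in step 9 should close the ring by ipso substitution of silicon, because the β-silyl-stabilised Wheland intermediate makes the silylated carbon far more reactive than any C–H position. This gives 15 with loss of Me3SiCl.

Step 10. What may go wrong: loss of the sulfonates before hydrazone formation is complete, which would expose the acyl-activated ring C to migration between the two oxygens of ring D; azine formation; or incomplete loss of N2 in the macrocycle. The fallback separates the two events; it sets out from 15 and returns at 17. Ionic hydrogenation (Et3SiH, CF3CO2H, CH2Cl2, rt to 40 °C) reduces the electron-rich aryl ketone through its benzylic cation to the macrocyclic bis(methanesulfonate) of the target F10. Only then are the mesylates cleaved (KOH, MeOH–THF, 65 °C, acidic work-up) to give 17.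

Step 4. What may go wrong: slow fluoride displacement next to the electron-releasing benzyloxy group, so that ester saponification or aldol-type condensation of the arylacetate with the aldehyde overtakes the substitution. The fallback makes the same ether by copper catalysis, independent of carbonyl activation; it sets out from 7 and returns at 8. Purchasable 4-bromo-3-hydroxybenzaldehyde is benzylated (BnBr, K2CO3, acetone) to 3-(benzyloxy)-4-bromobenzaldehyde F11, and Ullmann etherification of 7 with F11 (CuI 10 mol%, picolinic acid 20 mol%, K3PO4, DMSO, 90 °C) gives 8.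

**Further compounds**

F1 | step 9 | 4-(benzyloxy)-3-[4-(trimethylsilyl)phenoxy]benzaldehyde | O=Cc1ccc(OCc2ccccc2)c(Oc2ccc(cc2)[Si](C)(C)C)c1
F2 | step 9 | methyl 2-{3-[2-(benzyloxy)-4-(hydroxymethyl)phenoxy]phenyl}acetate | COC(=O)Cc1cccc(Oc2ccc(CO)cc2OCc2ccccc2)c1
F3 | step 9 | ({3-(benzyloxy)-4-[3-(2-methoxy-2-oxoethyl)phenoxy]phenyl}methyl)triphenylphosphonium bromide | [Br-].COC(=O)Cc1cccc(Oc2ccc(C[P+](c3ccccc3)(c3ccccc3)c3ccccc3)cc2OCc2ccccc2)c1
F4 | step 9 | methyl 2-(3-{2-(benzyloxy)-4-[(triphenylphosphoranylidene)methyl]phenoxy}phenyl)acetate | COC(=O)Cc1cccc(Oc2ccc(C=P(c3ccccc3)(c3ccccc3)c3ccccc3)cc2OCc2ccccc2)c1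
F5 | step 9 | methyl 2-{3-[2-(benzyloxy)-4-(2-{4-(benzyloxy)-3-[4-(trimethylsilyl)phenoxy]phenyl}ethenyl)phenoxy]phenyl}acetate (E/Z mixture) | COC(=O)Cc1cccc(Oc2ccc(C=Cc3ccc(OCc4ccccc4)c(Oc4ccc(cc4)[Si](C)(C)C)c3)cc2OCc2ccccc2)c1
F6 | step 9 | methyl 2-{3-[2-hydroxy-4-(2-{4-hydroxy-3-[4-(trimethylsilyl)phenoxy]phenyl}ethyl)phenoxy]phenyl}acetate | COC(=O)Cc1cccc(Oc2ccc(CCc3ccc(O)c(Oc4ccc(cc4)[Si](C)(C)C)c3)cc2O)c1
F7 | step 9 | methyl 2-{3-[2-(methanesulfonyloxy)-4-(2-{4-(methanesulfonyloxy)-3-[4-(trimethylsilyl)phenoxy]phenyl}ethyl)phenoxy]phenyl}acetate | COC(=O)Cc1cccc(Oc2ccc(CCc3ccc(OS(C)(=O)=O)c(Oc4ccc(cc4)[Si](C)(C)C)c3)cc2OS(C)(=O)=O)c1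
F8 | step 9 | 2-{3-[2-(methanesulfonyloxy)-4-(2-{4-(methanesulfonyloxy)-3-[4-(trimethylsilyl)phenoxy]phenyl}ethyl)phenoxy]phenyl}acetic acid | OC(=O)Cc1cccc(Oc2ccc(CCc3ccc(OS(C)(=O)=O)c(Oc4ccc(cc4)[Si](C)(C)C)c3)cc2OS(C)(=O)=O)c1
F9 | step 9 | 2-{3-[2-(methanesulfonyloxy)-4-(2-{4-(methanesulfonyloxy)-3-[4-(trimethylsilyl)phenoxy]phenyl}ethyl)phenoxy]phenyl}acetyl chloride | ClC(=O)Cc1cccc(Oc2ccc(CCc3ccc(OS(C)(=O)=O)c(Oc4ccc(cc4)[Si](C)(C)C)c3)cc2OS(C)(=O)=O)c1
F10 | step 10 | macrocyclic bis(methanesulfonate) of the target (both OH as OSO2Me, bridge fully reduced) | CS(=O)(=O)Oc1cc2ccc1Oc1cccc(c1)CCc1ccc(cc1)Oc1cc(ccc1OS(C)(=O)=O)CC2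
F11 | step 4 | 3-(benzyloxy)-4-bromobenzaldehyde | O=Cc1ccc(Br)c(OCc2ccccc2)c1
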